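The 2,6,6-trimethylcyclohexene ring is read as a masked β-keto ester: the methyl-bearing sp2 carbon is a ketone, the first side-chain carbon an ester, the gem-dimethyl carbon a prenyl-derived tertiary cation. One flask joins methyl acetoacetate dianion and prenyl bromide, then SnCl4 closes the ring: this [3+3] annulation forges the ring CH2–CH2 bond and the hindered bond from the chain-bearing sp2 carbon to the quaternary carbon. The ring then enters last, as a cyclogeranyl ylide, onto an epoxy aldehyde that already holds the 1,2-dioxane; this core comes from geraniol by Sharpless epoxidation, anti-crotylation, invertive perhydrolysis of the tertiary epoxide carbon and SN2 peroxide closure.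

Key step: step 1

Remark on the chemistry: chain carbons are numbered from the carboxyl carbon (C1) to the CH2 on the ring (C12); the alkenes made in steps 16 and 19 (C7=C8 and C11=C12) are expected as E/Z mixtures and are written without geometry because step 20 saturates both; 4 is racemic at an enolizable carbon and 20 is used as the racemate.

Step 1
Reactants: 1 methyl acetoacetate; 2 prenyl bromide (1-bromo-3-methylbut-2-ene)
Product: 4 methyl 2,2-dimethyl-6-oxocyclohexane-1-carboxylate, via keto ester 3 (not isolated)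
Conditions: NaH, THF, 0 °C; n-BuLi, 0 °C; 2, 0 °C to rt; HCl in Et2O (1 equiv); solvent switch to CH2Cl2; SnCl4 (1.5 equiv), 0 °C to rt
Reagents that add atoms: none
Why: The sodium lithium dianion of 1 reacts at its terminal carbon with the primary allylic bromide (SN2; acetoacetate dianion γ-alkylation) and so makes the ring CH2–CH2 bond in 3. After protonation, SnCl4 chelates the β-keto ester, the HCl set free protonates the trisubstituted alkene, and the tertiary cation is captured by the central enol carbon, which makes the bond between the future chain-bearing sp2 carbon and the gem-dimethyl carbon (closest known type: Lewis acid cyclization of olefinic β-keto esters, a cation–olefin cyclization). The cyclohexanone ring closes in a 6-endo-trig mode with respect to the protonated alkene, with Markovnikov regiochemistry. The only new stereocentre, the ester-bearing carbon, is racemic and enolizable and is erased in step 2. The step needs γ- over α-alkylation, which the more basic terminal carbanion of the dianion secures, and C- over O-capture of the cation, which the tin chelate secures by leaving the central carbon as the nucleophile and the carbocycle as the thermodynamic product.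

Step 2
Reactants: 4 methyl 2,2-dimethyl-6-oxocyclohexane-1-carboxylate
Product: 5 methyl 6,6-dimethyl-2-(trifluoromethylsulfonyloxy)cyclohex-1-ene-1-carboxylate
Conditions: NaH, Et2O, 0 °C; Tf2O, 0 °C
Reagents that add atoms: trifluoromethanesulfonic anhydride, O=S(=O)(OS(=O)(=O)C(F)(F)F)C(F)(F)F
Why: The doubly activated α-hydrogen of 4 is removed by NaH and the sodium enolate is trapped on oxygen by Tf2O (enol triflate formation), which places the future ring alkene between the ester-bearing carbon and the former ketone carbon.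

Step 3
Reactants: 5 enol triflate
Product: 6 methyl 2,6,6-trimethylcyclohex-1-ene-1-carboxylate
Conditions: MeMgBr, Fe(acac)3 (5 mol%), THF/NMP, −30 °C
Reagents that add atoms: methylmagnesium bromide, C[Mg]Br
Why: Iron-catalysed cross-coupling of the alkenyl triflate with the methyl Grignard reagent (Kumada-type coupling) should replace the triflate by methyl faster than the Grignard reagent attacks the hindered ester at low temperature.

Step 4
Reactants: 6 methyl 2,6,6-trimethylcyclohex-1-ene-1-carboxylate
Product: 7 (2,6,6-trimethylcyclohex-1-en-1-yl)methanol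
Conditions: LiAlH4, Et2O, 0 °C to rt
Reagents that add atoms: none
Why: Hydride reduction of the twisted conjugated ester (LiAlH4 ester reduction) proceeds by 1,2-addition only and gives the primary allylic alcohol.

Step 5
Reactants: 7 (2,6,6-trimethylcyclohex-1-en-1-yl)methanol
Product: 8 triphenyl[(2,6,6-trimethylcyclohex-1-en-1-yl)methyl]phosphonium bromide
Conditions: Ph3P·HBr, CH2Cl2, rt
Reagents that add atoms: triphenylphosphine hydrobromide, [Br-].[PH+](c1ccccc1)(c1ccccc1)c1ccccc1
Why: Protonation of the allylic alcohol and capture of the allylic cation by triphenylphosphine at the unhindered primary carbon (allylic substitution) gives the phosphonium salt.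

Step 6
Reactants: 9 geraniol
Product: 10 [(2R,3R)-3-methyl-3-(4-methylpent-3-en-1-yl)oxiran-2-yl]methanol
Conditions: Ti(OiPr)4 (5 mol%), D-(−)-diethyl tartrate (6 mol%), t-BuOOH, 4 Å molecular sieves, CH2Cl2, −20 °C
Reagents that add atoms: tert-butyl hydroperoxide, CC(C)(C)OO
Why: Sharpless asymmetric epoxidation is hydroxyl-directed and so touches only the allylic alkene, and the D-(−)-tartrate complex delivers oxygen to the face that gives the (2R,3R)-epoxide, which fixes the carbon that will carry the tertiary peroxide oxygen after one inversion.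

Step 7
Reactants: 10 (2R,3R)-epoxy alcohol
Product: 11 tert-butyl{[(2R,3R)-3-methyl-3-(4-methylpent-3-en-1-yl)oxiran-2-yl]methoxy}diphenylsilane
Conditions: TBDPSCl, imidazole, CH2Cl2, 0 °C to rt
Reagents that add atoms: tert-butyl(chloro)diphenylsilane, CC(C)(C)[Si](Cl)(c1ccccc1)c1ccccc1
Why: Silylation of the primary alcohol (silyl ether formation) keeps this oxygen out of the later mesylation and peroxide closure.

Step 8
Reactants: 11 epoxy silyl ether
Product: 12 3-[(2R,3R)-3-(TBDPS-oxymethyl)-2-methyloxiran-2-yl]propanal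
Conditions: O3, CH2Cl2, −78 °C; PPh3, −78 °C to rt
Reagents that add atoms: ozone, [O-][O+]=O
Why: Ozonolysis with reductive work-up cleaves the only alkene to the aldehyde and leaves the epoxide and the silyl ether untouched.

Step 9
Reactants: 12 epoxy aldehyde
Product: 13 (3S,4R)-6-[(2R,3R)-3-(TBDPS-oxymethyl)-2-methyloxiran-2-yl]-3-methylhex-1-en-4-ol
Conditions: (−)-(E)-crotyl-B(Ipc)2 [from (+)-α-pinene], THF, −78 °C; NaOH, H2O2, 0 °C to rt
Reagents that add atoms: (−)-(E)-crotyldiisopinocampheylborane, C/C=C/CB([C@@H]1C[C@@H]2C[C@H]([C@H]1C)C2(C)C)[C@@H]1C[C@@H]2C[C@H]([C@H]1C)C2(C)C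
Why: Brown crotylboration through a chair-like six-membered transition state transfers the E-crotyl group to give the anti relationship of methyl and hydroxyl, and the isopinocampheyl groups from (+)-α-pinene direct the attack to the Si face of the aldehyde, which sets the (4R)-carbinol and (3S)-methyl centres under reagent control.

Step 10
Reactants: 13 anti homoallylic alcohol
Product: 14 (3S,4R)-6-[(2R,3R)-3-(TBDPS-oxymethyl)-2-methyloxiran-2-yl]-3-methylhex-1-en-4-yl methanesulfonate
Conditions: MsCl, Et3N, CH2Cl2, 0 °C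
Reagents that add atoms: methanesulfonyl chloride, CS(=O)(=O)Cl
Why: Sulfonylation of the secondary alcohol (mesylate formation) proceeds with retention and turns this oxygen into the leaving group for the peroxide closure.

Step 11
Reactants: 14 epoxy mesylate
Product: 16 (1R)-2-(TBDPS-oxy)-1-{(3S,6S)-6-[(2S)-but-3-en-2-yl]-3-methyl-1,2-dioxan-3-yl}ethan-1-ol, via hydroperoxide 15 (not isolated)
Conditions: H2O2 (anhydrous, in Et2O), H3PMo12O40 (2 mol%), rt; aqueous wash; KOtBu (1.05 equiv), THF, 0 °C
Reagents that add atoms: hydrogen peroxide, OO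
Why: Acid-catalysed perhydrolysis opens the trisubstituted epoxide at its tertiary carbon with inversion (borderline SN2 epoxide opening), and the potassium hydroperoxide then displaces the secondary mesylate in a 6-exo-tet SN2 ring closure with inversion, so both peroxide-bearing carbons of the 1,2-dioxane are set by stereospecific substitution.

Step 12
Reactants: 16 vinyl dioxane
Product: 17 methyl (2R)-2-{(3S,6S)-6-[(1R)-2-(TBDPS-oxy)-1-hydroxyethyl]-6-methyl-1,2-dioxan-3-yl}propanoate
Conditions: O3, NaOH (2.5 M in MeOH), CH2Cl2, −78 °C; AcOH quench at −78 °C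
Reagents that add atoms: ozone, [O-][O+]=O; methanol, CO
Why: Ozonolysis in methanolic NaOH (Marshall ozonolysis) converts the terminal vinyl group directly into the methyl ester, and the cold, short exposure to base should leave the adjacent methyl-bearing stereocentre and the peroxide intact.

Step 13
Reactants: 17 silyl ether ester
Product: 19 methyl (2R)-2-[(3S,6S)-6-formyl-6-methyl-1,2-dioxan-3-yl]propanoate, via diol 18 (not isolated)
Conditions: Bu4NF, AcOH, THF, 0 °C; NaIO4, THF/H2O (pH 7), rt
Reagents that add atoms: none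
Why: Fluoride desilylation followed by periodate glycol cleavage (Malaprade reaction) excises the CH2OH carbon and leaves an α-peroxy aldehyde that has no α-hydrogen and cannot epimerize.

Step 14
Reactants: 20 2-methyl-2-vinyloxirane
Product: 21 (2E)-4-chloro-2-methylbut-2-en-1-ol
Conditions: TiCl4, CH2Cl2, −85 °C
Reagents that add atoms: titanium tetrachloride, Cl[Ti](Cl)(Cl)Cl
Why: Lewis acid-promoted SN2′ opening of the vinyl oxirane by chloride gives the primary allylic chloride with the thermodynamically favoured E-trisubstituted alkene.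

Step 15
Reactants: 21 (2E)-4-chloro-2-methylbut-2-en-1-ol
Product: 22 [(2E)-4-hydroxy-3-methylbut-2-en-1-yl]triphenylphosphonium chloride
Conditions: PPh3, MeCN, reflux
Reagents that add atoms: triphenylphosphine, c1ccc(cc1)P(c1ccccc1)c1ccccc1
Why: SN2 quaternization of triphenylphosphine by the primary allylic chloride gives the phosphonium salt without touching the alkene geometry.

Step 16
Reactants: 19 α-peroxy aldehyde; 22 hydroxy phosphonium chloride
Product: 24 methyl (2R)-2-{(3S,6S)-6-[(3E)-5-hydroxy-4-methylpenta-1,3-dien-1-yl]-6-methyl-1,2-dioxan-3-yl}propanoate, via ylide 23 (not isolated)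
Conditions: 22, NaN(SiMe3)2 (2.1 equiv), THF, −78 °C; 19, −78 to 0 °C
Reagents that add atoms: none
Why: Deprotonation of the hydroxyl and of the P–CH2 group gives an alkoxide ylide that adds to the unenolizable aldehyde at low temperature (Wittig olefination), the trisubstituted alkene should keep its E geometry, and the geometry of the new disubstituted alkene is irrelevant because it is reduced in step 20.

Step 17
Reactants: 24 dienol
Product: 25 methyl (2R)-2-[(3S,6S)-6-{2-[(2S,3S)-3-(hydroxymethyl)-3-methyloxiran-2-yl]ethenyl}-6-methyl-1,2-dioxan-3-yl]propanoate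
Conditions: Ti(OiPr)4, L-(+)-diethyl tartrate, t-BuOOH, 4 Å molecular sieves, CH2Cl2, −20 °C
Reagents that add atoms: tert-butyl hydroperoxide, CC(C)(C)OO
Why: Sharpless asymmetric epoxidation epoxidizes only the alkene of the allylic alcohol, and the L-(+)-tartrate complex delivers oxygen to the face that gives the (2S,3S)-epoxy alcohol, which sets both epoxide stereocentres under reagent control irrespective of the remote dioxane centres.

Step 18
Reactants: 25 epoxy alcohol
Product: 26 methyl (2R)-2-[(3S,6S)-6-{2-[(2S,3R)-3-formyl-3-methyloxiran-2-yl]ethenyl}-6-methyl-1,2-dioxan-3-yl]propanoate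
Conditions: Dess–Martin periodinane, NaHCO3, CH2Cl2, 0 °C
Reagents that add atoms: none
Why: Dess–Martin oxidation under bicarbonate buffer converts the primary epoxy alcohol into the epoxy aldehyde, whose α-carbon is quaternary and cannot epimerize.

Step 19
Reactants: 26 epoxy aldehyde; 8 cyclogeranyl phosphonium bromide
Product: 28 methyl (2R)-2-[(3S,6S)-6-methyl-6-{2-[(2S,3S)-3-methyl-3-[2-(2,6,6-trimethylcyclohex-1-en-1-yl)ethenyl]oxiran-2-yl]ethenyl}-1,2-dioxan-3-yl]propanoate, via ylide 27 (not isolated)
Conditions: 8, NaN(SiMe3)2, THF, 0 °C; 26, −78 °C to rt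
Reagents that add atoms: none
Why: The cyclogeranyl ylide, formed with a salt-free amide base, should add to the aldehyde by Wittig olefination and join the ring to the chain, and the E/Z ratio of the new alkene does not matter.

Step 20
Reactants: 28 bis-alkene ester
Product: 29 methyl (2R)-2-[(3S,6R)-6-methyl-6-{2-[(2S,3S)-3-methyl-3-[2-(2,6,6-trimethylcyclohex-1-en-1-yl)ethyl]oxiran-2-yl]ethyl}-1,2-dioxan-3-yl]propanoate
Conditions: 2-nitrobenzenesulfonohydrazide (excess), Et3N, CH2Cl2, rt
Reagents that add atoms: none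
Why: Diimide generated in situ transfers hydrogen in a concerted syn fashion to the two 1,2-disubstituted alkenes (diimide reduction), while the hindered tetrasubstituted ring alkene, the O–O bond, the epoxide and the ester should not react, so the E/Z mixtures converge on one compound.

Step 21
Reactants: 29 methyl ester
Product: 30 (2R)-2-[(3S,6R)-6-methyl-6-{2-[(2S,3S)-3-methyl-3-[2-(2,6,6-trimethylcyclohex-1-en-1-yl)ethyl]oxiran-2-yl]ethyl}-1,2-dioxan-3-yl]propanoic acid
Conditions: LiOH, THF/H2O, 0 °C; aq. NaH2PO4 to pH 5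
Reagents that add atoms: lithium hydroxide, [Li+].[OH-]
Why: Saponification with LiOH at low temperature (ester hydrolysis) followed by buffered acidification should free the acid without base-induced opening of the dioxane or acid-induced opening of the epoxide.

Compound list
1 | methyl acetoacetate | CC(=O)CC(=O)OC | starting material
2 | prenyl bromide (1-bromo-3-methylbut-2-ene) | CC(C)=CCBr | starting material
3 | methyl 7-methyl-3-oxooct-6-enoate | COC(=O)CC(=O)CCC=C(C)C | intermediate
4 | methyl 2,2-dimethyl-6-oxocyclohexane-1-carboxylate (racemic) | COC(=O)C1C(=O)CCCC1(C)C | intermediate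
5 | methyl 6,6-dimethyl-2-(trifluoromethylsulfonyloxy)cyclohex-1-ene-1-carboxylate | COC(=O)C1=C(OS(=O)(=O)C(F)(F)F)CCCC1(C)C | intermediate
6 | methyl 2,6,6-trimethylcyclohex-1-ene-1-carboxylate | COC(=O)C1=C(C)CCCC1(C)C | intermediate
7 | (2,6,6-trimethylcyclohex-1-en-1-yl)methanol | OCC1=C(C)CCCC1(C)C | intermediate
8 | triphenyl[(2,6,6-trimethylcyclohex-1-en-1-yl)methyl]phosphonium bromide | CC1=C(C[P+](c2ccccc2)(c2ccccc2)c2ccccc2)C(C)(C)CCC1.[Br-] | intermediate
9 | geraniol | CC(C)=CCC/C(C)=C/CO | starting material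
10 | [(2R,3R)-3-methyl-3-(4-methylpent-3-en-1-yl)oxiran-2-yl]methanol | OC[C@H]1O[C@]1(C)CCC=C(C)C | intermediate
11 | tert-butyl{[(2R,3R)-3-methyl-3-(4-methylpent-3-en-1-yl)oxiran-2-yl]methoxy}diphenylsilane | CC(C)(C)[Si](c1ccccc1)(c1ccccc1)OC[C@H]1O[C@]1(C)CCC=C(C)C | intermediate
12 | 3-[(2R,3R)-3-(tert-butyldiphenylsilyloxymethyl)-2-methyloxiran-2-yl]propanal | CC(C)(C)[Si](c1ccccc1)(c1ccccc1)OC[C@H]1O[C@]1(C)CCC=O | intermediate
13 | (3S,4R)-6-[(2R,3R)-3-(tert-butyldiphenylsilyloxymethyl)-2-methyloxiran-2-yl]-3-methylhex-1-en-4-ol | CC(C)(C)[Si](c1ccccc1)(c1ccccc1)OC[C@H]1O[C@]1(C)CC[C@@H](O)[C@@H](C)C=C | intermediate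
14 | (3S,4R)-6-[(2R,3R)-3-(tert-butyldiphenylsilyloxymethyl)-2-methyloxiran-2-yl]-3-methylhex-1-en-4-yl methanesulfonate | CC(C)(C)[Si](c1ccccc1)(c1ccccc1)OC[C@H]1O[C@]1(C)CC[C@@H](OS(C)(=O)=O)[C@@H](C)C=C | intermediate
15 | (2R,3S,6R,7S)-1-(tert-butyldiphenylsilyloxy)-3-hydroperoxy-2-hydroxy-3,7-dimethylnon-8-en-6-yl methanesulfonate | CC(C)(C)[Si](c1ccccc1)(c1ccccc1)OC[C@@H](O)[C@@](C)(OO)CC[C@@H](OS(C)(=O)=O)[C@@H](C)C=C | intermediate
16 | (1R)-2-(tert-butyldiphenylsilyloxy)-1-{(3S,6S)-6-[(2S)-but-3-en-2-yl]-3-methyl-1,2-dioxan-3-yl}ethan-1-ol | CC(C)(C)[Si](c1ccccc1)(c1ccccc1)OC[C@@H](O)[C@]1(C)CC[C@@H]([C@@H](C)C=C)OO1 | intermediate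
17 | methyl (2R)-2-{(3S,6S)-6-[(1R)-2-(tert-butyldiphenylsilyloxy)-1-hydroxyethyl]-6-methyl-1,2-dioxan-3-yl}propanoate | CC(C)(C)[Si](c1ccccc1)(c1ccccc1)OC[C@@H](O)[C@]1(C)CC[C@@H]([C@@H](C)C(=O)OC)OO1 | intermediate
18 | methyl (2R)-2-{(3S,6S)-6-[(1R)-1,2-dihydroxyethyl]-6-methyl-1,2-dioxan-3-yl}propanoate | OC[C@@H](O)[C@]1(C)CC[C@@H]([C@@H](C)C(=O)OC)OO1 | intermediate
19 | methyl (2R)-2-[(3S,6S)-6-formyl-6-methyl-1,2-dioxan-3-yl]propanoate | O=C[C@]1(C)CC[C@@H]([C@@H](C)C(=O)OC)OO1 | intermediate
20 | 2-methyl-2-vinyloxirane (racemic) | CC1(CO1)C=C | starting material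
21 | (2E)-4-chloro-2-methylbut-2-en-1-ol | OC/C(C)=C/CCl | intermediate
22 | [(2E)-4-hydroxy-3-methylbut-2-en-1-yl]triphenylphosphonium chloride | OC/C(C)=C/C[P+](c1ccccc1)(c1ccccc1)c1ccccc1.[Cl-] | intermediate
23 | sodium (2E)-2-methyl-4-(triphenylphosphoranylidene)but-2-en-1-olate | [Na+].[O-]C/C(C)=C/C=P(c1ccccc1)(c1ccccc1)c1ccccc1 | intermediate
24 | methyl (2R)-2-{(3S,6S)-6-[(3E)-5-hydroxy-4-methylpenta-1,3-dien-1-yl]-6-methyl-1,2-dioxan-3-yl}propanoate (1E/1Z mixture) | OC/C(C)=C/C=C[C@]1(C)CC[C@@H]([C@@H](C)C(=O)OC)OO1 | intermediate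
25 | methyl (2R)-2-[(3S,6S)-6-{2-[(2S,3S)-3-(hydroxymethyl)-3-methyloxiran-2-yl]ethenyl}-6-methyl-1,2-dioxan-3-yl]propanoate (E/Z mixture at the ethenyl group) | OC[C@]1(C)O[C@H]1C=C[C@]1(C)CC[C@@H]([C@@H](C)C(=O)OC)OO1 | intermediate
26 | methyl (2R)-2-[(3S,6S)-6-{2-[(2S,3R)-3-formyl-3-methyloxiran-2-yl]ethenyl}-6-methyl-1,2-dioxan-3-yl]propanoate (E/Z mixture at the ethenyl group) | O=C[C@]1(C)O[C@H]1C=C[C@]1(C)CC[C@@H]([C@@H](C)C(=O)OC)OO1 | intermediate
27 | triphenyl[(2,6,6-trimethylcyclohex-1-en-1-yl)methylidene]phosphorane | CC1=C(C=P(c2ccccc2)(c2ccccc2)c2ccccc2)C(C)(C)CCC1 | intermediate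
28 | methyl (2R)-2-[(3S,6S)-6-methyl-6-{2-[(2S,3S)-3-methyl-3-[2-(2,6,6-trimethylcyclohex-1-en-1-yl)ethenyl]oxiran-2-yl]ethenyl}-1,2-dioxan-3-yl]propanoate (E/Z mixtures at both ethenyl groups) | CC1=C(C=C[C@]2(C)O[C@H]2C=C[C@]2(C)CC[C@@H]([C@@H](C)C(=O)OC)OO2)C(C)(C)CCC1 | intermediate
29 | methyl (2R)-2-[(3S,6R)-6-methyl-6-{2-[(2S,3S)-3-methyl-3-[2-(2,6,6-trimethylcyclohex-1-en-1-yl)ethyl]oxiran-2-yl]ethyl}-1,2-dioxan-3-yl]propanoate | CC1=C(CC[C@]2(C)O[C@H]2CC[C@]2(C)CC[C@@H]([C@@H](C)C(=O)OC)OO2)C(C)(C)CCC1 | intermediate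
30 | (2R)-2-[(3S,6R)-6-methyl-6-{2-[(2S,3S)-3-methyl-3-[2-(2,6,6-trimethylcyclohex-1-en-1-yl)ethyl]oxiran-2-yl]ethyl}-1,2-dioxan-3-yl]propanoic acid | CC1=C(CC[C@]2(C)O[C@H]2CC[C@]2(C)CC[C@@H]([C@@H](C)C(=O)O)OO2)C(C)(C)CCC1 | target

Total step count: 21 steps.
Longest linear sequence: 14 steps (geraniol 9 to 30, steps 6–13 and 16–21).

Steps most likely to fail

Step 11. The tertiary epoxide carbon may ionize before hydrogen peroxide attacks, which would erode the configuration of the quaternary peroxide carbon, and the basic ring closure may lose the mesylate by elimination instead of substitution. The fallback sets out from 14 and reverses the order of the two C–O bond formations. Displacement of the mesylate by hydroperoxide anion (50% H2O2, KOH, MeOH/THF, 0 °C to rt; SN2 with inversion) should give the epoxy hydroperoxide F1. A Lewis acid (Yb(OTf)3, CH2Cl2, −20 °C) should then let the secondary hydroperoxide open the epoxide at its tertiary carbon from the back in a 6-exo closure, which comes back to the route at 16.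

Step 16. The strongly basic allylic ylide may attack the peroxide or the ester, and delocalization in the ylide may partly scramble the E geometry of the trisubstituted alkene, which would later give a diastereomeric epoxide. The fallback sets out from 19 and uses only stabilized, neutral ylides. Wittig reaction with (triphenylphosphoranylidene)acetaldehyde (toluene, 60 °C) should give the enal F2. A second Wittig reaction with 2-(triphenylphosphoranylidene)propanal (toluene, 80 °C) should give the dienal F3 with an E-trisubstituted alkene. Luche reduction (NaBH4, CeCl3, MeOH, −40 °C) comes back to the route at 24, as its all-E isomer.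

Step 19. Addition of the hindered cyclogeranyl ylide to the α-quaternary epoxy aldehyde may be slow, so that base-induced opening of the vinyl epoxide competes. The fallback sets out from 7 and replaces the phosphorus ylide by a smaller sulfonyl carbanion. Mitsunobu thioetherification with 1-phenyl-1H-tetrazole-5-thiol (PPh3, diisopropyl azodicarboxylate, THF) should give the tetrazolyl sulfide F4. Oxidation ((NH4)6Mo7O24, H2O2, EtOH, 0 °C) should give the sulfone F5. Julia–Kocienski olefination of 26 (KN(SiMe3)2, THF, −78 °C) comes back to the route at 28.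

Further compounds
F1 | step 11 | tert-butyl{[(2R,3R)-3-[(3S,4S)-3-hydroperoxy-4-methylhex-5-en-1-yl]-3-methyloxiran-2-yl]methoxy}diphenylsilane | CC(C)(C)[Si](c1ccccc1)(c1ccccc1)OC[C@H]1O[C@]1(C)CC[C@H](OO)[C@@H](C)C=C
F2 | step 16 | methyl (2R)-2-{(3S,6S)-6-methyl-6-[(1E)-3-oxoprop-1-en-1-yl]-1,2-dioxan-3-yl}propanoate | O=C/C=C/[C@]1(C)CC[C@@H]([C@@H](C)C(=O)OC)OO1
F3 | step 16 | methyl (2R)-2-{(3S,6S)-6-methyl-6-[(1E,3E)-4-methyl-5-oxopenta-1,3-dien-1-yl]-1,2-dioxan-3-yl}propanoate | O=C/C(C)=C/C=C/[C@]1(C)CC[C@@H]([C@@H](C)C(=O)OC)OO1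
F4 | step 19 | 1-phenyl-5-{[(2,6,6-trimethylcyclohex-1-en-1-yl)methyl]sulfanyl}-1H-tetrazole | CC1=C(CSc2nnnn2-c2ccccc2)C(C)(C)CCC1
F5 | step 19 | 1-phenyl-5-{[(2,6,6-trimethylcyclohex-1-en-1-yl)methyl]sulfonyl}-1H-tetrazole | CC1=C(CS(=O)(=O)c2nnnn2-c2ccccc2)C(C)(C)CCC1
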